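(Readings and results were generated by integration with made-up constants; noise was put on by code.)

A small charge has to be booked before it is spent, so keep a ledger of the limiting reagent. By the overall equation that is the starting material, 0.150 M against 0.165 M of partner in the ochre run.

| flask | starting material | partner | time |
|---|---|---|---|
| ochre | 0.150 M | 0.165 M |  |
| grey | 0.0750 M | 0.0900 M |  |
| green | 0.0750 M | 0.165 M |  |
| teal | 0.150 M | 0.250 M |  |
| amber | 0.150 M | 0.165 M | 96 min |

- ochre run (time / min: [target] / M): 1.3: 0.0052; 2.9: 0.0106; 6.4: 0.0233; 14: 0.0468; 32: 0.0617
- grey run (time / min: [target] / M): 1.3: 0.0011; 2.9: 0.0049; 6.4: 0.0108; 14: 0.0195; 32: 0.0286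
- green run (time / min: [target] / M): 1.3: 0; 2.9: 0.0052; 6.4: 0.0101; 14: 0.0243; 32: 0.0283
- teal run (time / min: [target] / M): 1.3: 9 × 10⁻⁴; 2.9: 0.0121; 6.4: 0.0265; 14: 0.0545; 32: 0.0595

(readings scatter by 0.002 M)

- Overall: starting material + partner -> target.
- Constant volume, constant temperature.
- Readings of a species count what is bound in complexes too.
- An order is taken over about fifteen percent of the charge, up and down.

1. order of the initial rate in [partner], near the charge of the ochre run, the rate being that where two percent of its starting material are target
2. order of the initial rate in [starting material], near the charge of the ochre run, the rate being that where two percent of its starting material are target (one fixed amount of target, the same in the runs compared)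
3. target in the amber run at 96 min, as a share of the starting material charged

1. Open the amber account. Amber has the ochre charge, so use the ochre readings and book 0.150 M of starting material.

2. Compare rates. Ochre makes target at 0.00364 M min⁻¹ up to 6.4 min, but at 8.28 × 10⁻⁴ M min⁻¹ between 14 min and 32 min. That is about a quarter of the early rate, so the ochre rate falls as the run goes on.

3. Enter the target. Define the ceiling share as [target] at 32 min in the ochre run over the starting material charged: 41.1%. The scatter of one reading is worth 1.33% of that charge.

4. Test it against partner. At 32 min, the grey run stands at 38.1%, the green run at 37.7% and the teal run at 39.7%. Green carries 2.20 partner per starting material, ochre 1.10, yet the green share reads lower than the ochre share, with the starting material changed as well.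

5. Close the books. Target takes 0.0617 M, and the open entry is 0.0883 M, which these readings cannot split.

6. Commit: amber at 96 min holds the ceiling share, 41.1%.

The forecast gives orders of 0.25 in partner and 1 in starting material, and 43%, higher than my share, reading the stall as “a first-order loss of an active species”.

The simulation gives orders of 0.35 and 0.68, and 40.6% for amber, 0.50 percentage points below the ceiling share.

    starting material + partner → intermediate (1.686 M⁻¹ min⁻¹)
    intermediate → target (0.6720 min⁻¹)
    2 partner ⇌ idle reagent dimer, settled at all times (105.0 M⁻¹)
    target + partner → side product (1.380 M⁻¹ min⁻¹)

Partner reacts with target with constant 1.38 M⁻¹ min⁻¹, and with starting material with constant 1.69 M⁻¹ min⁻¹. Now carry the ceiling share to the grey run: it gives 0.0308 M for that charge, and a quarter of the charge is 60.8% of this amount. The ochre run reached a quarter of its own charge at 10.2 min, the grey run at 13.4 min.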